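**Plan**

1. Numbering: the core is numbered as a naphthalene (ring A: C1–C4, C4a, C8a; ring B: C4a, C5–C8, C8a); the side chain on C5 is C1'–C5'.
2. Retrosynthetic cuts, latest first: C7–O and C1–CH2O; C8a–C1 and C4–C4a (ring A); C2'–C3' and C1'=C2' (side chain); C4a–C5 and C6–C7 (ring B, Diels–Alder).
3. Enabling feature: without ring A and the C7 oxygen, ring B is a 4,4-disubstituted cyclohex-2-enone (C8 carbonyl, C8a=C4a alkene, quaternary C5 carrying methyl and C1' beside the beta carbon C4a, methyl on C6). This is the retron of a 1-amino-3-siloxydiene plus alpha-methyl enal cycloaddition with loss of the nitrogen group.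
4. Forward order: ring B (steps 1–4); side chain by methylenation and B-alkyl Suzuki coupling (5–9); C7 oxygen (10–11); ring A by conjugate addition, re-oxidation, C8a iodination and palladium enolate alkenylation (12–17); C1 quaternary centre, acetate and diosphenol (18–22).
5. Stereochemistry: C5 from the chiral chromium–salen catalyst of the cycloaddition; C1 from a chiral scandium–bipyridine hydroxymethylation; the 3'E alkene from syn hydrozirconation; centres at C4a, C6, C7 and C8 are transient.

Key step: step 4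

Remark: the diene carries a benzyl(methoxycarbonyl)amino group instead of a dialkylamino group, because a basic, acid-labile enamine would not survive the cationic chromium Lewis acid; the nitrogen group still leaves when the enone is formed.
Remark: the antipode of the salen ligand (step 4) and of the bipyridine ligand (step 19) is the one that delivers the drawn C5 and C1 configurations; both antipodes are available and the sense is to be fixed in a test run.
Remark: stereocentres that arise at C4a, C6, C7, C8 and (in 27) C1 later return to sp2 carbons or are reset; they are drawn as the expected isomer or left undefined, and mixtures are carried forward.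
Remark: R = (E)-5-(tert-butyldimethylsilyloxy)-3-methylpent-3-en-1-yl; TBS = tert-butyldimethylsilyl; TMS = trimethylsilyl; monocyclic intermediates are named as cyclohexenones (ring C1, C2, C3, C4, C5, C6 = C8, C8a, C4a, C5, C6, C7 of the final numbering).

**Route**

Step 1
Reactants: 1 (E)-4-methoxybut-3-en-2-one
Product: 2 (Z)-4-(benzylamino)but-3-en-2-one
Conditions: BnNH2, CH2Cl2, 0 °C → rt
Reagents that add atoms: benzylamine, NCc1ccccc1
Why: Conjugate addition–elimination of the amine on the vinylogous ester replaces methoxide and gives the hydrogen-bonded Z enaminone.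

Step 2
Reactants: 2 (Z)-4-(benzylamino)but-3-en-2-one
Product: 3 methyl benzyl[(E)-3-oxobut-1-en-1-yl]carbamate
Conditions: NaN(SiMe3)2, THF, −78 °C; ClCO2Me, −78 → 0 °C
Reagents that add atoms: methyl chloroformate, COC(=O)Cl
Why: N-acylation of the deprotonated vinylogous amide with the chloroformate gives the vinylogous imide, which relaxes to the E isomer once the N–H hydrogen bond is gone.

Step 3
Reactants: 3 methyl benzyl[(E)-3-oxobut-1-en-1-yl]carbamate
Product: 4 methyl benzyl[(1E)-3-(tert-butyldimethylsilyloxy)buta-1,3-dien-1-yl]carbamate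
Conditions: KN(SiMe3)2, THF, −78 °C; TBSCl, −78 °C → rt
Reagents that add atoms: tert-butyldimethylsilyl chloride, CC(C)(C)[Si](C)(C)Cl
Why: Kinetic deprotonation of the methyl ketone and O-silylation of the cross-conjugated enolate is the standard entry to 1-amido-3-siloxybutadienes and leaves the E enamide untouched.

Step 4
Reactants: 4 methyl benzyl[(1E)-3-(tert-butyldimethylsilyloxy)buta-1,3-dien-1-yl]carbamate; 5 (E)-2-methylbut-2-enal
Product: 8 (1R,6S)-1,6-dimethyl-4-oxocyclohex-2-ene-1-carbaldehyde (4-formyl-4,5-dimethylcyclohex-2-enone), via silyl enol ether cycloadduct 6 (not isolated), via keto carbamate 7 (not isolated)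
Conditions: (salen)CrSbF6 (5 mol%), 4 Å MS, CH2Cl2, −20 °C → rt; then aq. HF, MeCN, 0 °C; then DBU, CH2Cl2, rt
Reagents that add atoms: none
Why: The cationic trivalent chromium centre binds the formyl oxygen of 5, and the electron-rich diene 4 adds in a concerted, asynchronous [4+2] cycloaddition in which its CH2 terminus (C7) bonds to the enal beta carbon (C6) and its nitrogen-bearing terminus (C4a) to the alpha carbon (C5); the closest known reaction is the chromium–salen catalysed enantioselective Diels–Alder reaction of 1-amido-3-siloxydienes with alpha-substituted acroleins, extended here to an alpha,beta-disubstituted enal. Ring B closes by intermolecular cycloaddition, C4a–C5 and C6–C7 forming in the same step. The C5 configuration is set by the chiral salen ligand, which shields one enantioface of the coordinated enal, and the C5 and C6 methyl groups come out cis because addition to the E alkene is suprafacial; the endo centre at C4a is transient. The step needs regio- and enantioface selectivity: the first follows from the polarised diene (nitrogen donor at C4a, siloxy group at C8), the second from the catalyst, helped by the carbamate, which keeps the diene stable to the Lewis acid and slows the uncatalysed background reaction. Fluoride then cleaves the silyl enol ether to ketone 7 and DBU expels the carbamate by E1cB elimination to give the C8 enone 8.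

Step 5
Reactants: 8 (1R,6S)-1,6-dimethyl-4-oxocyclohex-2-ene-1-carbaldehyde
Product: 9 4-ethenyl-4,5-dimethylcyclohex-2-en-1-one (configuration as in 8)
Conditions: Ph3PCH3Br, KN(SiMe3)2, THF, 0 °C; then 8, −78 → 0 °C
Reagents that add atoms: methyltriphenylphosphonium bromide, C[P+](c1ccccc1)(c1ccccc1)c1ccccc1.[Br-]
Why: Wittig methylenation is chemoselective because the non-stabilised ylide adds to the aldehyde much faster than to the conjugated ketone at low temperature, and the aldehyde has no alpha hydrogen, so C5 cannot epimerise.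

Step 6
Reactants: 10 but-2-yn-1-ol
Product: 11 tert-butyl(but-2-yn-1-yloxy)dimethylsilane
Conditions: TBSCl, imidazole, CH2Cl2, rt
Reagents that add atoms: tert-butyldimethylsilyl chloride, CC(C)(C)[Si](C)(C)Cl
Why: Standard silylation of a primary alcohol masks the hydroxyl for the organometallic steps that follow.

Step 7
Reactants: 11 tert-butyl(but-2-yn-1-yloxy)dimethylsilane
Product: 13 (E)-tert-butyl[(3-iodobut-2-en-1-yl)oxy]dimethylsilane, via alkenylzirconocene chloride 12 (not isolated)
Conditions: Cp2Zr(H)Cl (2 equiv), THF, 50 °C; then I2, 0 °C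
Reagents that add atoms: iodine, II
Why: Syn hydrozirconation, with excess reagent equilibrating zirconium to the methyl-bearing carbon remote from the silyloxymethyl group, and iodinolysis with retention give the E iodide that fixes the C3'=C4' geometry.

Step 8
Reactants: 9 4-ethenyl-4,5-dimethylcyclohex-2-en-1-one; 13 (E)-tert-butyl[(3-iodobut-2-en-1-yl)oxy]dimethylsilane
Product: 15 4-R-4,5-dimethylcyclohex-2-en-1-ol (C1 epimers), via bis(boryl) adduct 14 (not isolated)
Conditions: 9-BBN (2.6 equiv), THF, 0 °C → rt; then aq. Cs2CO3, 13, Pd(dppf)Cl2 (5 mol%), AsPh3, DMF, rt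
Reagents that add atoms: none
Why: 9-BBN hydroborates the terminal vinyl group at C2' and, as a known 1,2-reductant of enones, also takes C8 to the allylic borinate, after which B-alkyl Suzuki–Miyaura coupling with 13 forms C2'–C3' with retention of the E geometry and aqueous base frees the C8 alcohol.

Step 9
Reactants: 15 4-R-4,5-dimethylcyclohex-2-en-1-ol
Product: 16 4-R-4,5-dimethylcyclohex-2-en-1-one
Conditions: Dess–Martin periodinane, NaHCO3, CH2Cl2, 0 °C → rt
Reagents that add atoms: none
Why: Dess–Martin oxidation returns the secondary allylic alcohol to the enone without touching the trisubstituted alkene or the silyl ether, so both C8 epimers converge.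

Step 10
Reactants: 16 4-R-4,5-dimethylcyclohex-2-en-1-one
Product: 17 6-hydroxy-4-R-4,5-dimethylcyclohex-2-en-1-one (hydroxyl trans to the neighbouring methyl expected)
Conditions: NaN(SiMe3)2, THF, −78 °C; 2-(phenylsulfonyl)-3-phenyloxaziridine, −78 °C; aq. NH4Cl
Reagents that add atoms: 2-(phenylsulfonyl)-3-phenyloxaziridine, O=S(=O)(c1ccccc1)N1OC1c1ccccc1
Why: With C5 quaternary the enone has only alpha' hydrogens at C7, so the amide base gives the cross-conjugated enolate cleanly and electrophilic oxygen transfer from the N-sulfonyloxaziridine (enolate hydroxylation) occurs at C7, expected anti to the C6 methyl.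

Step 11
Reactants: 17 6-hydroxy-4-R-4,5-dimethylcyclohex-2-en-1-one
Product: 18 6-(tert-butyldimethylsilyloxy)-4-R-4,5-dimethylcyclohex-2-en-1-one
Conditions: TBSOTf (1.1 equiv), 2,6-lutidine, CH2Cl2, −78 °C
Reagents that add atoms: tert-butyldimethylsilyl trifluoromethanesulfonate, CC(C)(C)[Si](C)(C)OS(=O)(=O)C(F)(F)F
Why: Silyl triflate with a hindered pyridine base protects the alpha-ketol hydroxyl as a silyl ether that tolerates the cuprate, palladium and Lewis acid steps and is removed together with the side-chain silyl group in step 21.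

Step 12
Reactants: 19 pent-1-en-3-one
Product: 21 2-(2-bromoethyl)-2-ethyl-5,5-dimethyl-1,3-dioxane, via 1-bromopentan-3-one 20 (not isolated)
Conditions: HBr (g), CH2Cl2, 0 °C; then 2,2-dimethylpropane-1,3-diol, HC(OEt)3, TsOH (cat.), rt
Reagents that add atoms: hydrogen bromide, Br; 2,2-dimethylpropane-1,3-diol, OCC(C)(C)CO
Why: Conjugate addition of HBr to the vinyl ketone followed by acid-catalysed ketalisation with the 1,3-diol (water taken up by the orthoformate) gives a beta-bromo ketal whose Grignard reagent is thermally stable.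

Step 13
Reactants: 18 6-(tert-butyldimethylsilyloxy)-4-R-4,5-dimethylcyclohex-2-en-1-one; 21 2-(2-bromoethyl)-2-ethyl-5,5-dimethyl-1,3-dioxane
Product: 23 6-(tert-butyldimethylsilyloxy)-3-[2-(2-ethyl-5,5-dimethyl-1,3-dioxan-2-yl)ethyl]-4-R-4,5-dimethyl-1-(trimethylsilyloxy)cyclohex-1-ene (C3 epimers), via Grignard reagent 22 (not isolated)
Conditions: 21, Mg, THF, rt; then CuBr·SMe2 (20 mol%), TMSCl, HMPA, 18, THF, −78 °C; Et3N quench
Reagents that add atoms: chlorotrimethylsilane, C[Si](C)(C)Cl
Why: Copper-catalysed, chlorosilane-accelerated conjugate addition of the Grignard reagent forms C4–C4a at the only beta carbon despite the neighbouring quaternary C5, and trapping the enolate as its silyl ether fixes the C8–C8a enol regiochemistry for re-oxidation.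

Step 14
Reactants: 23 silyl enol ether from step 13
Product: 24 6-(tert-butyldimethylsilyloxy)-3-[2-(2-ethyl-5,5-dimethyl-1,3-dioxan-2-yl)ethyl]-4-R-4,5-dimethylcyclohex-2-en-1-one
Conditions: Pd(OAc)2 (1.1 equiv), MeCN, rt
Reagents that add atoms: none
Why: Saegusa–Ito oxidation proceeds through the divalent palladium enolate at C8a and beta-hydride elimination of the C4a hydrogen, restoring the C8a=C4a enone, now substituted at C4a, and erasing the C4a stereocentre.

Step 15
Reactants: 24 enone ketal from step 14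
Product: 25 6-(tert-butyldimethylsilyloxy)-3-[2-(2-ethyl-5,5-dimethyl-1,3-dioxan-2-yl)ethyl]-2-iodo-4-R-4,5-dimethylcyclohex-2-en-1-one
Conditions: I2, pyridine, DMAP (cat.), CH2Cl2, rt → 40 °C
Reagents that add atoms: iodine, II
Why: Alpha-iodination of enones with iodine and a pyridine base (addition at the enone followed by elimination) places iodine on C8a, the only vinylic C–H, and leaves the isolated trisubstituted alkene alone because its iodine adduct reverts.

Step 16
Reactants: 25 iodo enone ketal from step 15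
Product: 26 6-(tert-butyldimethylsilyloxy)-2-iodo-4-R-4,5-dimethyl-3-(3-oxopentyl)cyclohex-2-en-1-one
Conditions: PPTS, acetone/H2O (10:1), 55 °C
Reagents that add atoms: water, O
Why: Mild acid-catalysed ketal hydrolysis frees the C2 ketone while the silyl ethers and the vinyl iodide persist under these buffered conditions.

Step 17
Reactants: 26 iodo enone diketone from step 16
Product: 27 7-(tert-butyldimethylsilyloxy)-5-R-1,5,6-trimethyl-3,4,6,7-tetrahydronaphthalene-2,8(1H,5H)-dione (C1 epimers)
Conditions: Pd(PPh3)4 (10 mol%), KOPh (2.5 equiv), THF, 65 °C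
Reagents that add atoms: none
Why: Palladium-catalysed intramolecular alpha-alkenylation of a ketone (oxidative addition of zerovalent palladium into C8a–I, capture of the potassium enolate, reductive elimination) forms C8a–C1 and closes ring A as the six-membered ring, the enolate on the C3 side being able to give only a four-membered ring; 27 may arise as C1 epimers or as the C1=C8a ene-dione tautomer, all of which converge in step 18.

Step 18
Reactants: 27 bicyclic diketone from step 17
Product: 28 7-(tert-butyldimethylsilyloxy)-5-R-1,5,6-trimethyl-2-(trimethylsilyloxy)-4,5,6,7-tetrahydronaphthalen-8(3H)-one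
Conditions: TMSOTf (1.1 equiv), Et3N, CH2Cl2, −78 → 0 °C
Reagents that add atoms: trimethylsilyl trifluoromethanesulfonate, C[Si](C)(C)OS(=O)(=O)C(F)(F)F
Why: Soft enolisation removes the most acidic hydrogen (C1–H, alpha to the C2 carbonyl and allylic to C4a=C8a, or C4a–H of the ene-dione tautomer) and gives the conjugated C2 silyl enol ether regioselectively, while the hindered alpha-silyloxy ketone at C8 stays untouched with one equivalent of reagent.

Step 19
Reactants: 28 silyl dienol ether from step 18
Product: 29 (1S)-7-(tert-butyldimethylsilyloxy)-1-(hydroxymethyl)-5-R-1,5,6-trimethyl-3,4,6,7-tetrahydronaphthalene-2,8(1H,5H)-dione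
Conditions: Sc(OTf)3 (10 mol%), chiral 6,6'-bis(1-hydroxy-2,2-dimethylpropyl)-2,2'-bipyridine (12 mol%), aq. HCHO, DME/H2O, −20 °C
Reagents that add atoms: formaldehyde, C=O
Why: Catalytic asymmetric hydroxymethylation of the silyl enol ether of an alpha-methyl ketone with aqueous formaldehyde (Mukaiyama aldol under a chiral Sc(OTf)3–bipyridine complex) attacks at C1 because the C4a=C8a alkene is an electron-poor enone, and the quaternary C1 configuration is set by the ligand since the C5 centre is too remote to bias the faces.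

Step 20
Reactants: 29 hydroxymethyl diketone from step 19
Product: 30 [(1S)-7-(tert-butyldimethylsilyloxy)-5-R-1,5,6-trimethyl-2,8-dioxo-1,2,3,4,5,6,7,8-octahydronaphthalen-1-yl]methyl acetate
Conditions: Ac2O, pyridine, DMAP (cat.), CH2Cl2, 0 °C
Reagents that add atoms: acetic anhydride, CC(=O)OC(C)=O
Why: Acylation of the neopentyl primary alcohol under mild nucleophilic catalysis installs the acetate before the beta-hydroxy ketone can undergo retro-aldol cleavage, and C1 has no hydrogen, so the beta-acetoxy ketone cannot eliminate.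

Step 21
Reactants: 30 acetate from step 20
Product: 31 [(1S)-7-hydroxy-5-[(E)-5-hydroxy-3-methylpent-3-en-1-yl]-1,5,6-trimethyl-2,8-dioxo-1,2,3,4,5,6,7,8-octahydronaphthalen-1-yl]methyl acetate
Conditions: aq. HF (48%), MeCN, 0 °C → rt
Reagents that add atoms: none
Why: Acidic fluoride cleaves both silyl ethers (primary allylic and alpha-keto secondary) without hydrolysing the acetate or disturbing the quaternary centres.

Step 22
Reactants: 31 diol from step 21
Product: 33 [(1S,5S)-7-hydroxy-5-[(3E)-5-hydroxy-3-methylpent-3-en-1-yl]-1,5,6-trimethyl-2,8-dioxo-1,2,3,4,5,8-hexahydronaphthalen-1-yl]methyl acetate (CNP0512382.1), via 1,2-diketone 32 (not isolated)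
Conditions: Cu(OAc)2·H2O (2.2 equiv), AcOH/H2O (4:1), rt → 50 °C; EDTA work-up
Reagents that add atoms: none
Why: Cu(OAc)2 oxidises alpha-hydroxy ketones to 1,2-diketones through the ene-diol while leaving ordinary alcohols such as the primary allylic one untouched, and the C7/C8 diketone can enolise only toward C6, giving the conjugated diosphenol and removing the C6 and C7 stereocentres.

**Compound list**

1 | (E)-4-methoxybut-3-en-2-one | CO/C=C/C(C)=O | starting material
2 | (Z)-4-(benzylamino)but-3-en-2-one | CC(=O)/C=C\NCc1ccccc1 | intermediate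
3 | methyl benzyl[(E)-3-oxobut-1-en-1-yl]carbamate | COC(=O)N(Cc1ccccc1)/C=C/C(C)=O | intermediate
4 | methyl benzyl[(1E)-3-(tert-butyldimethylsilyloxy)buta-1,3-dien-1-yl]carbamate | COC(=O)N(Cc1ccccc1)/C=C/C(=C)O[Si](C)(C)C(C)(C)C | intermediate
5 | (E)-2-methylbut-2-enal | C/C=C(\C)C=O | starting material
6 | methyl benzyl[3-(tert-butyldimethylsilyloxy)-6-formyl-5,6-dimethylcyclohex-2-en-1-yl]carbamate (endo adduct, N cis to CHO, methyls cis) | CC(C)(C)[Si](C)(C)OC1=C[C@H](N(Cc2ccccc2)C(=O)OC)[C@](C)(C=O)[C@@H](C)C1 | intermediate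
7 | methyl benzyl(2-formyl-2,3-dimethyl-5-oxocyclohexyl)carbamate | O=C1C[C@H](N(Cc2ccccc2)C(=O)OC)[C@](C)(C=O)[C@@H](C)C1 | intermediate
8 | (1R,6S)-1,6-dimethyl-4-oxocyclohex-2-ene-1-carbaldehyde | O=C1C=C[C@](C)(C=O)[C@@H](C)C1 | intermediate
9 | 4-ethenyl-4,5-dimethylcyclohex-2-en-1-one (configuration as in 8) | O=C1C=C[C@](C)(C=C)[C@@H](C)C1 | intermediate
10 | but-2-yn-1-ol | CC#CCO | starting material
11 | tert-butyl(but-2-yn-1-yloxy)dimethylsilane | CC#CCO[Si](C)(C)C(C)(C)C | intermediate
12 | [(E)-4-(tert-butyldimethylsilyloxy)but-2-en-2-yl]chlorobis(cyclopentadienyl)zirconium | C/C(=C\CO[Si](C)(C)C(C)(C)C)[Zr](Cl)(C1C=CC=C1)C1C=CC=C1 | intermediate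
13 | (E)-tert-butyl[(3-iodobut-2-en-1-yl)oxy]dimethylsilane | C/C(I)=C\CO[Si](C)(C)C(C)(C)C | intermediate
14 | bis(9-borabicyclo[3.3.1]nonan-9-yl) adduct of 9 (C2' borane, C8 borinate; C8 epimers) | O(B1C2CCCC1CCC2)C1C=C[C@](C)(CCB2C3CCCC2CCC3)[C@@H](C)C1 | intermediate
15 | 4-R-4,5-dimethylcyclohex-2-en-1-ol (C1 epimers) | OC1C=C[C@](C)(CC/C(C)=C/CO[Si](C)(C)C(C)(C)C)[C@@H](C)C1 | intermediate
16 | 4-R-4,5-dimethylcyclohex-2-en-1-one | O=C1C=C[C@](C)(CC/C(C)=C/CO[Si](C)(C)C(C)(C)C)[C@@H](C)C1 | intermediate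
17 | 6-hydroxy-4-R-4,5-dimethylcyclohex-2-en-1-one (OH trans to neighbouring methyl) | O=C1C=C[C@](C)(CC/C(C)=C/CO[Si](C)(C)C(C)(C)C)[C@@H](C)[C@@H]1O | intermediate
18 | 6-(tert-butyldimethylsilyloxy)-4-R-4,5-dimethylcyclohex-2-en-1-one | O=C1C=C[C@](C)(CC/C(C)=C/CO[Si](C)(C)C(C)(C)C)[C@@H](C)[C@@H]1O[Si](C)(C)C(C)(C)C | intermediate
19 | pent-1-en-3-one | C=CC(=O)CC | starting material
20 | 1-bromopentan-3-one | BrCCC(=O)CC | intermediate
21 | 2-(2-bromoethyl)-2-ethyl-5,5-dimethyl-1,3-dioxane | CCC1(CCBr)OCC(C)(C)CO1 | intermediate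
22 | [2-(2-ethyl-5,5-dimethyl-1,3-dioxan-2-yl)ethyl]magnesium bromide | CCC1(CC[Mg]Br)OCC(C)(C)CO1 | intermediate
23 | 6-(tert-butyldimethylsilyloxy)-3-[2-(2-ethyl-5,5-dimethyl-1,3-dioxan-2-yl)ethyl]-4-R-4,5-dimethyl-1-(trimethylsilyloxy)cyclohex-1-ene (C3 epimers) | C[Si](C)(C)OC1=CC(CCC2(CC)OCC(C)(C)CO2)[C@](C)(CC/C(C)=C/CO[Si](C)(C)C(C)(C)C)[C@@H](C)[C@@H]1O[Si](C)(C)C(C)(C)C | intermediate
24 | 6-(tert-butyldimethylsilyloxy)-3-[2-(2-ethyl-5,5-dimethyl-1,3-dioxan-2-yl)ethyl]-4-R-4,5-dimethylcyclohex-2-en-1-one | O=C1C=C(CCC2(CC)OCC(C)(C)CO2)[C@](C)(CC/C(C)=C/CO[Si](C)(C)C(C)(C)C)[C@@H](C)[C@@H]1O[Si](C)(C)C(C)(C)C | intermediate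
25 | 6-(tert-butyldimethylsilyloxy)-3-[2-(2-ethyl-5,5-dimethyl-1,3-dioxan-2-yl)ethyl]-2-iodo-4-R-4,5-dimethylcyclohex-2-en-1-one | O=C1C(I)=C(CCC2(CC)OCC(C)(C)CO2)[C@](C)(CC/C(C)=C/CO[Si](C)(C)C(C)(C)C)[C@@H](C)[C@@H]1O[Si](C)(C)C(C)(C)C | intermediate
26 | 6-(tert-butyldimethylsilyloxy)-2-iodo-4-R-4,5-dimethyl-3-(3-oxopentyl)cyclohex-2-en-1-one | O=C1C(I)=C(CCC(=O)CC)[C@](C)(CC/C(C)=C/CO[Si](C)(C)C(C)(C)C)[C@@H](C)[C@@H]1O[Si](C)(C)C(C)(C)C | intermediate
27 | 7-(tert-butyldimethylsilyloxy)-5-R-1,5,6-trimethyl-3,4,6,7-tetrahydronaphthalene-2,8(1H,5H)-dione (C1 epimers) | O=C1C2=C(CCC(=O)C2C)[C@](C)(CC/C(C)=C/CO[Si](C)(C)C(C)(C)C)[C@@H](C)[C@@H]1O[Si](C)(C)C(C)(C)C | intermediate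
28 | 7-(tert-butyldimethylsilyloxy)-5-R-1,5,6-trimethyl-2-(trimethylsilyloxy)-4,5,6,7-tetrahydronaphthalen-8(3H)-one | O=C1C2=C(CCC(O[Si](C)(C)C)=C2C)[C@](C)(CC/C(C)=C/CO[Si](C)(C)C(C)(C)C)[C@@H](C)[C@@H]1O[Si](C)(C)C(C)(C)C | intermediate
29 | (1S)-7-(tert-butyldimethylsilyloxy)-1-(hydroxymethyl)-5-R-1,5,6-trimethyl-3,4,6,7-tetrahydronaphthalene-2,8(1H,5H)-dione | O=C1C2=C(CCC(=O)[C@]2(C)CO)[C@](C)(CC/C(C)=C/CO[Si](C)(C)C(C)(C)C)[C@@H](C)[C@@H]1O[Si](C)(C)C(C)(C)C | intermediate
30 | [(1S)-7-(tert-butyldimethylsilyloxy)-5-R-1,5,6-trimethyl-2,8-dioxo-1,2,3,4,5,6,7,8-octahydronaphthalen-1-yl]methyl acetate | O=C1C2=C(CCC(=O)[C@]2(C)COC(C)=O)[C@](C)(CC/C(C)=C/CO[Si](C)(C)C(C)(C)C)[C@@H](C)[C@@H]1O[Si](C)(C)C(C)(C)C | intermediate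
31 | [(1S)-7-hydroxy-5-[(E)-5-hydroxy-3-methylpent-3-en-1-yl]-1,5,6-trimethyl-2,8-dioxo-1,2,3,4,5,6,7,8-octahydronaphthalen-1-yl]methyl acetate | O=C1C2=C(CCC(=O)[C@]2(C)COC(C)=O)[C@](C)(CC/C(C)=C/CO)[C@@H](C)[C@@H]1O | intermediate
32 | [(1S)-5-[(E)-5-hydroxy-3-methylpent-3-en-1-yl]-1,5,6-trimethyl-2,7,8-trioxo-1,2,3,4,5,6,7,8-octahydronaphthalen-1-yl]methyl acetate | O=C1C2=C(CCC(=O)[C@]2(C)COC(C)=O)[C@](C)(CC/C(C)=C/CO)[C@@H](C)C1=O | intermediate
33 | [(1S,5S)-7-hydroxy-5-[(3E)-5-hydroxy-3-methylpent-3-en-1-yl]-1,5,6-trimethyl-2,8-dioxo-1,2,3,4,5,8-hexahydronaphthalen-1-yl]methyl acetate | O=C1C2=C(CCC(=O)[C@]2(C)COC(C)=O)[C@](C)(CC/C(C)=C/CO)C(C)=C1O | target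

**Step count and risks**

Total step count: 22 steps.
Longest linear sequence: 19 steps (steps 1–5, 8–11 and 13–22); steps 6–7 and step 12 are side branches.

Steps most likely to fail:

Step 15. Delivery of iodine to C8a may be blocked, because the addition–elimination pathway needs a nucleophile or iodine to engage C4a, which is flanked by the quaternary C5 and already carries the ring A tether. The fallback introduces the halogen through enol ether chemistry, which does not depend on attack at C4a. It sets out from 23: N-bromosuccinimide in THF at −78 °C would give the C8a bromo ketone F3. Soft enolisation (TMSOTf, Et3N) toward the bromine-bearing carbon would give the bromo silyl enol ether F4, and a second N-bromosuccinimide treatment the C8a gem-dibromo ketone F5. Dehydrobromination with Li2CO3 and LiBr in DMF (loss of the C4a hydrogen) would give the 2-bromo enone ketal F6, and ketal hydrolysis as in step 16 the bromo enone diketone F7. The palladium-catalysed enolate alkenylation of step 17, applied to the vinyl bromide, returns to the route at 27.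

Step 19. Facial selection at C1 rests on the catalyst alone, since C5 is remote, and may be poor; hydrolysis of the silyl dienol ether back to 27 may also compete. The fallback sets out from 28: hydroxymethylation with aqueous formaldehyde and Sc(OTf)3 without chiral ligand would give 29 together with its C1 epimer, the epimeric hydroxymethyl diketone F8. The two are diastereomers, because C5 is fixed, and would be separated by chromatography. If needed, separation is helped by lipase-mediated acetylation with vinyl acetate, which acylates one epimer faster and so gives either 30 directly or the epimeric acetate F9 beside unchanged 29. Alcohol 29 is acetylated as in step 20 and the route is rejoined at 30. The unwanted epimer F8 (from F9 after methanolysis) is returned to 27 by retro-aldol loss of formaldehyde with K2CO3 in methanol.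

Step 4. Cycloaddition of the trisubstituted enal may be sluggish with the attenuated carbamate diene, and enantioface selection may erode at the higher temperature then needed. The fallback sets out from 5 and uses hydrogen-bond catalysis with a more nucleophilic diene: the purchased (E)-3-(tert-butyldimethylsilyloxy)-N,N-dimethylbuta-1,3-dien-1-amine F1 would be combined with 5 in toluene at −78 → −40 °C in the presence of a TADDOL diol as chiral hydrogen-bond donor. The resulting cycloadduct, the C4a dimethylamino silyl enol ether F2, loses the silyl group and dimethylamine on treatment with aqueous HF in MeCN, and the route is rejoined at 8.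

**Further compounds**

F1 | step 4 | (E)-3-(tert-butyldimethylsilyloxy)-N,N-dimethylbuta-1,3-dien-1-amine | CN(C)/C=C/C(=C)O[Si](C)(C)C(C)(C)C
F2 | step 4 | 4-(tert-butyldimethylsilyloxy)-2-(dimethylamino)-1,6-dimethylcyclohex-3-ene-1-carbaldehyde (endo adduct) | CC(C)(C)[Si](C)(C)OC1=C[C@H](N(C)C)[C@](C)(C=O)[C@@H](C)C1
F3 | step 15 | 2-bromo-6-(tert-butyldimethylsilyloxy)-3-[2-(2-ethyl-5,5-dimethyl-1,3-dioxan-2-yl)ethyl]-4-R-4,5-dimethylcyclohexan-1-one | O=C1C(Br)C(CCC2(CC)OCC(C)(C)CO2)[C@](C)(CC/C(C)=C/CO[Si](C)(C)C(C)(C)C)[C@@H](C)[C@@H]1O[Si](C)(C)C(C)(C)C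
F4 | step 15 | 2-bromo-6-(tert-butyldimethylsilyloxy)-3-[2-(2-ethyl-5,5-dimethyl-1,3-dioxan-2-yl)ethyl]-4-R-4,5-dimethyl-1-(trimethylsilyloxy)cyclohex-1-ene | C[Si](C)(C)OC1=C(Br)C(CCC2(CC)OCC(C)(C)CO2)[C@](C)(CC/C(C)=C/CO[Si](C)(C)C(C)(C)C)[C@@H](C)[C@@H]1O[Si](C)(C)C(C)(C)C
F5 | step 15 | 2,2-dibromo-6-(tert-butyldimethylsilyloxy)-3-[2-(2-ethyl-5,5-dimethyl-1,3-dioxan-2-yl)ethyl]-4-R-4,5-dimethylcyclohexan-1-one | O=C1C(Br)(Br)C(CCC2(CC)OCC(C)(C)CO2)[C@](C)(CC/C(C)=C/CO[Si](C)(C)C(C)(C)C)[C@@H](C)[C@@H]1O[Si](C)(C)C(C)(C)C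
F6 | step 15 | 2-bromo-6-(tert-butyldimethylsilyloxy)-3-[2-(2-ethyl-5,5-dimethyl-1,3-dioxan-2-yl)ethyl]-4-R-4,5-dimethylcyclohex-2-en-1-one | O=C1C(Br)=C(CCC2(CC)OCC(C)(C)CO2)[C@](C)(CC/C(C)=C/CO[Si](C)(C)C(C)(C)C)[C@@H](C)[C@@H]1O[Si](C)(C)C(C)(C)C
F7 | step 15 | 2-bromo-6-(tert-butyldimethylsilyloxy)-4-R-4,5-dimethyl-3-(3-oxopentyl)cyclohex-2-en-1-one | O=C1C(Br)=C(CCC(=O)CC)[C@](C)(CC/C(C)=C/CO[Si](C)(C)C(C)(C)C)[C@@H](C)[C@@H]1O[Si](C)(C)C(C)(C)C
F8 | step 19 | (1R)-7-(tert-butyldimethylsilyloxy)-1-(hydroxymethyl)-5-R-1,5,6-trimethyl-3,4,6,7-tetrahydronaphthalene-2,8(1H,5H)-dione (C1 epimer of 29) | O=C1C2=C(CCC(=O)[C@@]2(C)CO)[C@](C)(CC/C(C)=C/CO[Si](C)(C)C(C)(C)C)[C@@H](C)[C@@H]1O[Si](C)(C)C(C)(C)C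
F9 | step 19 | [(1R)-7-(tert-butyldimethylsilyloxy)-5-R-1,5,6-trimethyl-2,8-dioxo-1,2,3,4,5,6,7,8-octahydronaphthalen-1-yl]methyl acetate (C1 epimer of 30) | O=C1C2=C(CCC(=O)[C@@]2(C)COC(C)=O)[C@](C)(CC/C(C)=C/CO[Si](C)(C)C(C)(C)C)[C@@H](C)[C@@H]1O[Si](C)(C)C(C)(C)C
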